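The time of reading is 30 h: then the flasks south, north and south-east, which differ in temperature, are read for the Ej (monomer in chains) made from Ly (monomer) in the presence of Kj (initiator as charged).

| flask | Ly | Kj | temperature | remark | time |
|---|---|---|---|---|---|
| spring | 0.42 M | 3 mM | 5 °C | run made earlier |  |
| summer | 0.66 M | 3 mM | 25 °C | run made earlier |  |
| south | 0.30 M | 3.0 mM | 40 °C |  | 30 h |
| north | 0.30 M | 3.0 mM | 10 °C |  | 30 h |
| south-east | 0.30 M | 3.0 mM | 25 °C |  | 30 h |

| run | time / h | Ej / % | Ly / % |
|---|---|---|---|
| spring | 30.0 | 0 | 101 |
| spring | 60.0 | 0 | 101 |
| spring | 96.0 | 1 | 98 |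
| spring | 120 | 1 | 98 |
| spring | 144 | 2 | 98 |
| spring | 192 | 4 | 94 |
| spring | 240 | 5 | 93 |
| summer | 10.0 | 1 | 98 |
| summer | 20.0 | 5 | 94 |
| summer | 30.0 | 9 | 89 |
| summer | 40.0 | 14 | 81 |
| summer | 48.0 | 27 | 77 |
| summer | 60.0 | 38 | 61 |
| summer | 96.0 | 69 | 32 |

(scatter of a reading: 1.5 percentage points)

- the analysis behind the earlier runs scatters by 1.5 percentage points, standard deviation

* which flask leads in amount of Ej, in percent of the Ly charged ("all alike" within 1.5 percentage points) (south / north / south-east / all alike)
* how much Ej is there at the end, in percent of the Ly charged: south
* how much Ej is there at the end, in percent of the Ly charged: north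
* how much Ej is there at the end, in percent of the Ly charged: south-east

Both earlier runs start slowly and then speed up. If active chains grow in proportion to time, Ly decays in a pseudo-first-order way with a rate constant that itself grows with time. Integrating gives a closed form: minus the logarithm of the fraction of Ly left equals the square of the time divided by the square of a time τ, at which that logarithm has reached minus one.

The summer reading at 60.0 h, with Ly at 61%, gives τ as 85.3 h. The spring reading at 240 h, with Ly at 93%, gives 891 h, and both carry the scatter of their readings. The two runs differ in temperature as well as charge, so taking the inverse square of τ as proportional to the Ly charge is an assumption here. On that assumption south-east has 127 h, its acceleration time, the τ of a flask at the summer temperature with the south-east charge.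

At equal charge, the inverse square of τ in the summer run exceeds that in the spring run by a factor 69.4. With the logarithm of that inverse square taken as straight in temperature, south and north lie equally far from south-east, so it is multiplied or divided by 24.0. This reckoning gives 74.1% converted in south, 5.46% in south-east and 0.233% in north.

The forecast names south as leader, with 70% there, 7% in south-east and 0.3% in north. For south it stands lower than this reckoning, noting “Initiator exhaustion could also limit it”; for south-east and north it stands higher.

The flasks give 80.5% of Ej in south, 6.97% in south-east and 0.113% in north, so south leads, and the forecast for south is low by 10 percentage points.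

    Ly + Uj → Ve + Ej (k = 1.00 /M/h, Ea = 62.0 kJ/mol)
    Ly + Ve → Ej + Ve, rate k2*[Ve]*[Ly] (k = 120 /M/h, Ea = 55.0 kJ/mol)
    Kj → Uj (k = 0.0170 /h, Ea = 98.0 kJ/mol)
    Uj + Ej → Uj + Dz (k = 5.00 /M/h, Ea = 53.0 kJ/mol)
    (constants at 40 °C)

In south-east at 30.0 h, Kj stood at 92.6% of its charge, with Uj at 2.58% and Ve at 4.81% of that charge. Ly was then going 260 times faster by Ly + Ve than by Ly + Uj. The acceleration time leaves 94.6% of the Ly in south-east, against 93% in the flask.

For south-east read at 20 h, the acceleration time gives 2.45% converted; the computed Ej there is 2.53%.

The earlier runs and the new flask come from a simulation on assumed constants, and the scatter is random.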